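The earlier runs and the new flask were computed with constants of no real substance; noise was put on by code.

2.24 min⁻¹ against 0.703 min⁻¹: that was how fast I read the electrophile falling after the feed ended in Wednesday's and Thursday's runs, a factor of 3.19 for 1.58 times the nucleophile, so I looked for what the charge did not show.

| flask | electrophile | nucleophile | solid base | remark | time |
|---|---|---|---|---|---|
| Thursday's | 0.30 M (fed, over 2.0 min) | 1.2 equiv | 0.50 equiv | run made earlier; the fed solution adds 0.20 times the starting volume |  |
| Wednesday's | 0.30 M (fed, over 2.0 min) | 1.9 equiv | 0.50 equiv | run made earlier; the fed solution adds 0.20 times the starting volume |  |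
| Friday's | 0.45 M (fed, over 2.0 min) | 2.5 equiv | 0.50 equiv | run made earlier; the fed solution adds 0.20 times the starting volume |  |
| flask | 0.30 M (fed, over 2.0 min) | 2.50 equiv | 0.500 equiv | the fed solution adds 0.20 times the starting volume | 2.0 min |

| run | time / min | electrophile / % | target / % |
|---|---|---|---|
| Thursday's | 0.417 | 8.2 | 12.5 |
| Thursday's | 0.833 | 11.2 | 30.2 |
| Thursday's | 1.33 | 16.6 | 50.2 |
| Thursday's | 1.50 | 18.8 | 56.6 |
| Thursday's | 2.00 | 27.0 | 72.4 |
| Thursday's | 2.50 | 19.0 | 80.8 |
| Wednesday's | 0.167 | 4.1 | 4.4 |
| Wednesday's | 0.500 | 5.7 | 19.4 |
| Wednesday's | 0.833 | 7.2 | 34.8 |
| Wednesday's | 1.33 | 9.2 | 57.0 |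
| Wednesday's | 2.00 | 13.8 | 85.9 |
| Wednesday's | 2.50 | 4.5 | 95.9 |
| Friday's | 0.200 | 2.0 | 7.3 |
| Friday's | 0.667 | 3.3 | 30.1 |
| Friday's | 1.00 | 3.7 | 46.0 |
| Friday's | 1.50 | 5.7 | 69.9 |
| Friday's | 2.50 | 0.1 | 99.4 |

(each reading ± 0.3 percentage points)

- amounts are per litre of the starting volume; all of the dose is in the solution fed
- solid base is a solid; its amount is given per volume of the solution
- at the start none of the solid base is in solution
- percentages count the whole charge, also what has not yet gone in
- the earlier runs do not show how much of nucleophile is bound; that part of a forecast is a guess

- part of the electrophile that has reacted at 2.0 min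
- share of the unused nucleophile that is free and not bound as protonated nucleophile, at 2.0 min

Electrophile plus target matched what had been fed, so I kept a budget of free nucleophile per electrophile charged: the charge, minus two for each target, one coupled and one held as protonated nucleophile, plus a credit from the solid base. Requiring one constant for both runs, at their mean target over the last half minute, gave a credit of 52.1%, a reading with the scatter of the runs in it, to be set beside the 0.50 equiv of solid base charged, and 4.46 min⁻¹, the capture constant: the pseudo-first-order rate of electrophile loss per unit of budget, at 0.30 M and starting volume, thinned by volume growth and scaled with the charge. Friday's run held 5.7% at 1.50 min, where feed rate over capture rate gave me 5.30%.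

In the new flask I reckoned that the first drops met the full nucleophile charge, with a lifetime of 0.0897 min, far shorter than the dosing, so I expected the electrophile to stay a small holdup, feed rate over capture rate. Through the middle I expected the budget to shrink with each target and the holdup to creep up. At the end of the feed, with the credit carried over unchanged, a first round assuming no holdup gave 13.2%; putting that back gave 10.5%, and once more 10.9%. I therefore committed to 89.1% reacted and, as a guess, 77.0% free.

The forecast said 90.3% (88.5% to 92%) and 72% (66% to 78%), reasoning that “Each coupling uses one nucleophile and protonates another”.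

The flask gave 90.8% and 67.8%, the second below my guess.

    electrophile + nucleophile → acid set free + target (k = 0.300 M⁻¹ s⁻¹)
    nucleophile + acid set free ⇌ protonated nucleophile, settled at all times (K = 140 M⁻¹)
    acid set free + free base ⇌ salt of the base, settled at all times (K = 950 M⁻¹)
    acid set free → by-product carried off (k = 0.00290 s⁻¹)
    solid base ⇌ free base, rate k5*(cs5 - [free base]) while solid is left; crystals form when [free base] > cs5 (solubility = 0.180 M, k = 0.00800 s⁻¹)

At 2.00 min the electrophile's half-life by coupling in this flask was 0.14 min, short against the dosing time of 2.0 min, which corresponds to a capture rate of 4.86 min⁻¹ beside my 4.57 min⁻¹, with 9.15% of electrophile standing at that moment. For the neighbour flask charged at 0.51 M of electrophile, with the same equivalents, one round from my last holdup, with the same credit and K scaled by the charge, gives 6.38%, and that flask held 6.5%.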